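## Structural features

The target 24 is a (2S)-flavanone with the naringenin oxygen pattern (5-OH, 7-OH, 4'-OH) whose ring A carries at C6 a (2S)-1-methylpiperidin-2-yl group bound through C2''. Ring A, a phloroglucinol-type benzene, is fused to the dihydropyranone ring C through C4a and C8a; ring B sits on C2; the piperidine hangs from C6 by a single C6–C2'' bond between the oxygen-bearing carbons C5 and C7. The two stereocentres C2 and C2'' lie on opposite sides of ring A, five bonds apart, so neither can direct the other and each needs its own source of asymmetry. Fragile points are C2 (epimerised by base through retro-oxa-Michael opening to the chalcone), the benzylic C2''–N bond on a trioxygenated ring (can ionise in strong acid), the free phenol ring (nucleophilic at C8, easily oxidised) and the tertiary amine (adds to arynes and other electrophiles). The real difficulty is regiochemical: the piperidine must end at C6 and not at C8, which in a phloroglucinol-based approach means telling apart nearly identical oxygens, and this must be solved alongside two unrelated stereocentres. The key step exploits two features: ring C is attached at the adjacent carbons C8a (to O1) and C4a (to C4) with the C5 oxygen directly beside C4a, which is the pattern an oxygen nucleophile and a 3-alkoxyaryne deliver; and the ring A partner has a mirror plane through C6 and C8a, so the C6/C8 question never arises.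

## Logic of the disconnections

**24 from 23.** The three phenolic O–CH2Ph bonds are cut last. Free phenols would not survive aryne, hydride or oxidation chemistry, so all earlier work is done on a neutral ring system. The final cleavage must spare the C4 carbonyl, the benzylic C2–O1 bond and the benzylic C2''–N bond.

**23 from 22 from 21.** The N–CH3 carbon is traced back to the carbamate carbon of 21, and the C4 carbonyl to the C4 carbinol. The reduction that makes 21 leaves C4 at the alcohol level anyway, and that is the one point at which a strong hydride can turn the carbamate into N-methyl with no carbonyl in the way. The nitrogen mask needed for the aryne step thus becomes the N-methyl group in one operation. The hydride must leave all ether bonds alone, and the reoxidation must be non-basic (C2) and tolerate the amine.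

**21 from 20.** The C2–H, C3–H and C4–H bonds are cut. Removing the C2 stereocentre gives a flat chromone that tolerates fluoride at high temperature, and C2 is then set late by a chiral catalyst. The demand is face selectivity from the catalyst alone, without help or hindrance from C2''.

**20 from 15 and 17.** C8a–O1, C4a–C4 and O1–C2 are cut together, which removes ring C and ring B in one stroke and leaves a ring A piece derived from a symmetric phenol. The forward step needs regioselective addition to an unsymmetrical aryne, acyl transfer faster than protonation of the aryl anion, 6-endo rather than 5-exo closure, and a nitrogen that cannot add to the aryne.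

**17 from 16.** The C(sp)–CO2H bond is cut; carboxylation of the acetylide is the only demand.

**15 from 12 from 11.** The C–Si and O–triflyl bonds are traced to an ortho-bromophenol, and the C–Br bond to 11. Because 11 has two equivalent ortho positions, bromination has no regiochemical choice. The organolithium step must outrun attack on the carbamate.

**11 from 9.** This is a protecting-group exchange: N-sulfinyl to N-Boc, and the para O-acetal to free OH. Both old groups are acid-labile and fall together. The acid must be mild enough not to ionise the C2''–N bond.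

**9 from 5 and 6 (through 7 and 8).** N–C6'' and C2''–C3'' are cut, which removes the piperidine ring and its stereocentre and leaves an aldimine and a four-carbon chain. The forward step needs high facial selectivity from the sulfinyl group despite two ortho ether oxygens.

**5 from 3 and 4; 3 from 2 from 1.** The C=N bond is cut, then the two ortho O–benzyl bonds, then the para O-acetal bond. The only demand is that the first protection goes to the para hydroxyl.

## Other disconnections considered

**Alternative 1:** The cut is C2''–C3'' and N1''–C6'' of the piperidine. In the forward step a 4-chlorobutyl Grignard reagent adds to the (R)-N-sulfinyl aldimine of a symmetric, protected ring A aldehyde and base then closes the ring by N-alkylation, giving A1.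
- In favour: one flask builds a ring, two bonds and the C2'' stereocentre under auxiliary control, with cheap reagents and a symmetric ring A.
- Against: as the defining step of a plan it leaves the harder half open, namely ring C, the C2 stereocentre and the way ring A is desymmetrised.
- Comparison: A1 contains neither ring C nor ring B, so on structure it is further from the target than 20. On mechanism, a chelated polar addition is as dependable as the aryne step, and on stereochemical content it is the better step, since it creates a stereocentre and the aryne insertion creates none. On step economy the two are equal, because A1 is the same compound as 9 and the chosen plan uses this annulation on the way to its aryne precursor. The two are complementary rather than competing.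

**Alternative 2:** The cut is through ring A itself (C5–C6, C7–C8 and C4a–C5). The chiral-pool ester A2 would be homologated to the siloxyalkyne A3. Heating A3 with the cyclobutenone A4 would then run a Danheiser benzannulation (4π opening to a vinylketene, [2+2] with the ynol ether, 4π opening, 6π closure, tautomerisation) to the phenol A5.
- In favour: C2'' is bought, not made, so there is no auxiliary and no diastereoselection. On this point it is the better plan. The three ring A oxygens emerge differently protected, so the site of ring C attachment is fixed by protecting groups; this is equal to or better than relying on symmetry.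
- Against: making A3 from A2 needs strongly basic ynolate chemistry next to an epimerisable α-amino centre. The thermal cascade uses a hindered alkyne. After A5, ring C, ring B and C2 are all still to be built (acylation at C4a, condensation, cyclisation, asymmetric control).
- Comparison: the key step builds ring A, so A5 is structurally further from the target than 20. The pericyclic cascade has regiochemistry set by ketene and ynol ether polarity, in principle as reliable as the aryne regiochemistry. Overall it is expected to be longer, because the differentiation it provides is not needed once symmetry is used.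

**Alternative 3:** The cut is C4–C4a. The acid A6, activated as its mixed trifluoroacetic anhydride, would acylate ring A ortho to the ether oxygen in an intramolecular Friedel–Crafts reaction, closing ring C to A7.
- In favour: C2 is carried in from an enantiopure 3-aryl-3-hydroxypropanoate, so no asymmetric hydrogenation and no reduction–reoxidation detour is needed. On redox economy it is the better plan. Ring A is symmetric, as in the chosen plan (equal). No aryne is involved, so the N-methyl group can be present from the start (better), and only one hydrogenolysis follows the key step (better on endgame length).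
- Against: the aryloxy-substituted benzylic carbon of A6 is the weak point. Under acidic acylation conditions it can ionise (racemisation) or eliminate to a cinnamic acid and the ring A phenol, which the ring B carbonate can only slow. Forming that ether with inversion from a hindered, electron-rich phenol is itself prone to elimination. The ammonium group beside the reacting ring lowers its nucleophilicity.
- Comparison: A7 has the target skeleton at the correct oxidation level, one step closer than 20. Mechanistically it is an electrophilic substitution with a stereocentre at risk, against an aryne insertion with none at risk. The step count to the precursor is similar. The chosen plan gives up redox economy in exchange for building ring C while no labile stereocentre is present.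

Key step: step 9

Assumption: the (R,R) antipode of the carbene precursor SINpEt·HBF4 is taken as the one that delivers 2S in step 10; if a test on a simple flavone shows the opposite sense, the (S,S) antipode is used and nothing else changes.

Remark: 15 and 20 map atom for atom onto 24 (piperidine at C6, both centres S), so neither skeleton needs correction; the Boc group of 15 is kept because it is also the latent N-methyl group.

Step 1
Reactants: 1 2,4,6-trihydroxybenzaldehyde
Product: 2 2,6-dihydroxy-4-(methoxymethoxy)benzaldehyde
Conditions: MOMCl (1.05 equiv), i-Pr2NEt, THF, 0 °C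
Reagents that add atoms: chloromethyl methyl ether (MOMCl), COCCl
Why: O-alkylation of the most acidic phenol; the para hydroxyl is the vinylogous acid of the aldehyde and is neither hydrogen-bonded to nor flanked by the formyl group, so one equivalent of MOMCl should go there first, and any bis-ether is removed by chromatography.

Step 2
Reactants: 2 2,6-dihydroxy-4-(methoxymethoxy)benzaldehyde
Product: 3 2,6-bis(benzyloxy)-4-(methoxymethoxy)benzaldehyde
Conditions: BnBr, K2CO3, DMF, 60 °C
Reagents that add atoms: benzyl bromide, BrCc1ccccc1
Why: Williamson ether synthesis on the two equivalent ortho hydroxyls; the electron-poor ring favours O- over C-benzylation and the acetal is stable to carbonate.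

Step 3
Reactants: 3 2,6-bis(benzyloxy)-4-(methoxymethoxy)benzaldehyde; 4 (R)-tert-butanesulfinamide
Product: 5 (R,E)-N-[2,6-bis(benzyloxy)-4-(methoxymethoxy)benzylidene]-2-methylpropane-2-sulfinamide
Conditions: Ti(OEt)4, THF, 60 °C
Reagents that add atoms: none
Why: Ti(OEt)4-mediated condensation to the N-sulfinyl aldimine; the Lewis acid activates the hindered, electron-rich aldehyde and scavenges water, and only the E aldimine is expected.

Step 4
Reactants: 5 (R,E)-N-[2,6-bis(benzyloxy)-4-(methoxymethoxy)benzylidene]-2-methylpropane-2-sulfinamide; 6 1-bromo-4-chlorobutane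
Product: 9 (2S)-2-[2,6-bis(benzyloxy)-4-(methoxymethoxy)phenyl]-1-[(R)-tert-butylsulfinyl]piperidine, via 4-chlorobutylmagnesium bromide 7 (not isolated), via open-chain chloro sulfinamide 8 (not isolated)
Conditions: Mg, THF, rt (forms 7); then 5, toluene, −78 °C to rt; then KOtBu, THF, 0 °C to rt
Reagents that add atoms: none
Why: Magnesium inserts only into the C–Br bond; Grignard 1,2-addition to the N-sulfinyl aldimine in a non-coordinating solvent runs through a six-membered chair with magnesium on the sulfinyl oxygen, which for the (R) auxiliary and an aryl aldimine delivers the alkyl group to the face giving the (S) carbinamine 8; KOtBu then forms the sulfinamide anion, which closes the piperidine by 6-exo-tet N-alkylation without touching C2''.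

Step 5
Reactants: 9 (2S)-2-[2,6-bis(benzyloxy)-4-(methoxymethoxy)phenyl]-1-[(R)-tert-butylsulfinyl]piperidine
Product: 11 tert-butyl (2S)-2-[2,6-bis(benzyloxy)-4-hydroxyphenyl]piperidine-1-carboxylate, via aminophenol hydrochloride 10 (not isolated)
Conditions: HCl, MeOH, 0 °C to rt; evaporate; Boc2O, NaHCO3, THF/H2O, rt
Reagents that add atoms: di-tert-butyl dicarbonate, CC(C)(C)OC(=O)OC(=O)OC(C)(C)C
Why: Acidic methanolysis cleaves the N–S bond and the MOM acetal together while the amine is held as its ammonium salt; Boc2O in bicarbonate then acylates the amine in preference to the phenol, and any aryl carbonate is cleaved by a brief K2CO3/MeOH treatment.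

Step 6
Reactants: 11 tert-butyl (2S)-2-[2,6-bis(benzyloxy)-4-hydroxyphenyl]piperidine-1-carboxylate
Product: 12 tert-butyl (2S)-2-[2,6-bis(benzyloxy)-3-bromo-4-hydroxyphenyl]piperidine-1-carboxylate
Conditions: NBS (1.0 equiv), CH2Cl2, −78 to −20 °C
Reagents that add atoms: N-bromosuccinimide, O=C1CCC(=O)N1Br
Why: Electrophilic bromination of a phenol; the only free ring positions are the two equivalent ones ortho to the hydroxyl, so regiochemistry is not in question and dibromination is held back by stoichiometry and temperature.

Step 7
Reactants: 12 tert-butyl (2S)-2-[2,6-bis(benzyloxy)-3-bromo-4-hydroxyphenyl]piperidine-1-carboxylate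
Product: 15 3,5-bis(benzyloxy)-4-[(2S)-1-(tert-butoxycarbonyl)piperidin-2-yl]-2-(trimethylsilyl)phenyl trifluoromethanesulfonate, via aryl trimethylsilyl ether 13 (not isolated), via lithium ortho-silylphenoxide 14 (not isolated)
Conditions: HMDS, 80 °C; evaporate; n-BuLi, THF, −78 °C; PhNTf2, −78 °C to rt
Reagents that add atoms: hexamethyldisilazane, C[Si](C)(C)N[Si](C)(C)C; N-phenylbis(trifluoromethanesulfonimide), O=S(=O)(N(c1ccccc1)S(=O)(=O)C(F)(F)F)C(F)(F)F
Why: O-silylation, bromine–lithium exchange (faster at −78 °C than attack on the carbamate), 1,3 O-to-C silyl shift (retro-Brook rearrangement) to phenoxide 14 and O-triflation with a mild triflyl donor that leaves the Boc group alone; this is the standard sequence to ortho-silylaryl triflates.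

Step 8
Reactants: 16 1-(benzyloxy)-4-ethynylbenzene
Product: 17 3-[4-(benzyloxy)phenyl]propiolic acid
Conditions: n-BuLi, THF, −78 °C; CO2; aq. HCl
Reagents that add atoms: carbon dioxide, O=C=O
Why: Deprotonation of the terminal alkyne and carboxylation of the lithium acetylide; the benzyl ether is inert.

Step 9
Reactants: 15 3,5-bis(benzyloxy)-4-[(2S)-1-(tert-butoxycarbonyl)piperidin-2-yl]-2-(trimethylsilyl)phenyl trifluoromethanesulfonate; 17 3-[4-(benzyloxy)phenyl]propiolic acid
Product: 20 tert-butyl (2S)-2-[5,7-bis(benzyloxy)-2-[4-(benzyloxy)phenyl]-4-oxo-4H-chromen-6-yl]piperidine-1-carboxylate, via 3-alkoxyaryne 18 (not isolated), via ortho-acylphenoxide ynone 19 (not isolated)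
Conditions: 17 (1.5 equiv), CsF (4 equiv), THF, 125 °C, sealed tube
Reagents that add atoms: none
Why: Fluoride attacks silicon of 15 and triflate leaves, giving the 3-alkoxyaryne 18. The cesium carboxylate of 17 adds through oxygen to the aryne carbon remote from the flanking benzyloxy group (the future C8a), because the aryl anion then develops at the future C4a, where the adjacent C–O bond stabilises it inductively and the distorted aryne is less electrophilic. The aryl anion attacks the ester carbonyl two atoms away and the four-membered alkoxide opens to the ortho-acylphenoxide 19, a net insertion into the acid C–O bond; the closest known reaction type is fluoride-induced aryne insertion into carboxylic acids, in which arylpropiolic acids lead directly to flavones. The phenoxide then adds to the ynone in a 6-endo-dig oxa-Michael closure that forms O1–C2 and ring C; the 5-exo-dig mode to an aurone is disfavoured because the β-carbon is the electrophilic site of the aryl ynone under basic aprotic conditions. No stereocentre is created, and C2'' sees neither acid nor an ionising medium. The selectivities needed are the regiochemistry of aryne addition, secured by the C5 benzyloxy group, and acyl transfer over protonation of the aryl anion, favoured by the high temperature and by keeping the acid as its salt with excess CsF. Because 15 comes from a phenol with a mirror plane through C6 and C8a, either ortho position would give the same aryne, so no isomeric skeleton can form. The Boc carbamate keeps the nitrogen from adding to the aryne.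

Step 10
Reactants: 20 tert-butyl (2S)-2-[5,7-bis(benzyloxy)-2-[4-(benzyloxy)phenyl]-4-oxo-4H-chromen-6-yl]piperidine-1-carboxylate
Product: 21 tert-butyl (2S)-2-[(2S,4S)-5,7-bis(benzyloxy)-2-[4-(benzyloxy)phenyl]-4-hydroxychroman-6-yl]piperidine-1-carboxylate
Conditions: H2 (100 bar), Ru(cod)(2-methylallyl)2 (5 mol %), (R,R)-SINpEt·HBF4 (10 mol %), KOtBu (15 mol %), toluene, 40 °C
Reagents that add atoms: none
Why: Asymmetric hydrogenation of a flavone with a chiral ruthenium N-heterocyclic carbene catalyst formed in situ; H2 is added to one face of the C2=C3 bond under control of the carbene (the remote C2'' centre should not interfere) and the flavanone is reduced further, from the face opposite the C2 aryl group, to the cis carbinol, whose C4 configuration is erased in step 12; benzyl ethers and the carbamate are not touched.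

Step 11
Reactants: 21 tert-butyl (2S)-2-[(2S,4S)-5,7-bis(benzyloxy)-2-[4-(benzyloxy)phenyl]-4-hydroxychroman-6-yl]piperidine-1-carboxylate
Product: 22 (2S,4S)-5,7-bis(benzyloxy)-2-[4-(benzyloxy)phenyl]-6-[(2S)-1-methylpiperidin-2-yl]chroman-4-ol
Conditions: LiAlH4, THF, reflux; aq. NaOH work-up
Reagents that add atoms: none
Why: LiAlH4 reduction of a carbamate to an N-methyl amine (hydride addition, loss of tert-butoxide to the iminium ion, second hydride); with C4 at the alcohol level there is no carbonyl to protect, and aryl benzyl ethers and the ring C ether are inert to hydride.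

Step 12
Reactants: 22 (2S,4S)-5,7-bis(benzyloxy)-2-[4-(benzyloxy)phenyl]-6-[(2S)-1-methylpiperidin-2-yl]chroman-4-ol
Product: 23 (2S)-5,7-bis(benzyloxy)-2-[4-(benzyloxy)phenyl]-6-[(2S)-1-methylpiperidin-2-yl]chroman-4-one
Conditions: Dess–Martin periodinane, NaHCO3, CH2Cl2, 0 °C to rt
Reagents that add atoms: none
Why: Dess–Martin oxidation of the benzylic secondary alcohol to the aryl ketone under buffered, non-basic conditions, so C2 cannot epimerise by retro-oxa-Michael opening; the periodinane tolerates a tertiary amine.

Step 13
Reactants: 23 (2S)-5,7-bis(benzyloxy)-2-[4-(benzyloxy)phenyl]-6-[(2S)-1-methylpiperidin-2-yl]chroman-4-one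
Product: 24 (2S)-5,7-dihydroxy-2-(4-hydroxyphenyl)-6-[(2S)-1-methylpiperidin-2-yl]chroman-4-one
Conditions: H2 (1 atm), Pd/C (10 %), EtOAc/MeOH, rt
Reagents that add atoms: none
Why: Catalytic hydrogenolysis of the three aryl benzyl ethers, the usual last step for benzylated flavanones; aryl benzyl ethers should cleave well before the hindered cyclic benzylic amine, the C2–O1 bond or the conjugated C4 carbonyl, and the reaction is stopped after three equivalents of H2.

## Compound list

1 | 2,4,6-trihydroxybenzaldehyde | O=Cc1c(O)cc(O)cc1O | starting material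
2 | 2,6-dihydroxy-4-(methoxymethoxy)benzaldehyde | O=Cc1c(O)cc(OCOC)cc1O | intermediate
3 | 2,6-bis(benzyloxy)-4-(methoxymethoxy)benzaldehyde | O=Cc1c(OCc2ccccc2)cc(OCOC)cc1OCc1ccccc1 | intermediate
4 | (R)-tert-butanesulfinamide | CC(C)(C)[S@@](=O)N | starting material
5 | (R,E)-N-[2,6-bis(benzyloxy)-4-(methoxymethoxy)benzylidene]-2-methylpropane-2-sulfinamide | CC(C)(C)[S@@](=O)/N=C/c1c(OCc2ccccc2)cc(OCOC)cc1OCc1ccccc1 | intermediate
6 | 1-bromo-4-chlorobutane | ClCCCCBr | starting material
7 | 4-chlorobutylmagnesium bromide | ClCCCC[Mg]Br | intermediate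
8 | (R)-N-[(1S)-1-[2,6-bis(benzyloxy)-4-(methoxymethoxy)phenyl]-5-chloropentyl]-2-methylpropane-2-sulfinamide (N-magnesium salt in the flask) | CC(C)(C)[S@@](=O)N[C@@H](CCCCCl)c1c(OCc2ccccc2)cc(OCOC)cc1OCc1ccccc1 | intermediate
9 | (2S)-2-[2,6-bis(benzyloxy)-4-(methoxymethoxy)phenyl]-1-[(R)-tert-butylsulfinyl]piperidine | CC(C)(C)[S@@](=O)N1CCCC[C@H]1c1c(OCc2ccccc2)cc(OCOC)cc1OCc1ccccc1 | intermediate
10 | 3,5-bis(benzyloxy)-4-[(2S)-piperidin-2-yl]phenol hydrochloride | N1CCCC[C@H]1c1c(OCc2ccccc2)cc(O)cc1OCc1ccccc1.Cl | intermediate
11 | tert-butyl (2S)-2-[2,6-bis(benzyloxy)-4-hydroxyphenyl]piperidine-1-carboxylate | CC(C)(C)OC(=O)N1CCCC[C@H]1c1c(OCc2ccccc2)cc(O)cc1OCc1ccccc1 | intermediate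
12 | tert-butyl (2S)-2-[2,6-bis(benzyloxy)-3-bromo-4-hydroxyphenyl]piperidine-1-carboxylate | CC(C)(C)OC(=O)N1CCCC[C@H]1c1c(OCc2ccccc2)cc(O)c(Br)c1OCc1ccccc1 | intermediate
13 | tert-butyl (2S)-2-[2,6-bis(benzyloxy)-3-bromo-4-(trimethylsilyloxy)phenyl]piperidine-1-carboxylate | CC(C)(C)OC(=O)N1CCCC[C@H]1c1c(OCc2ccccc2)cc(O[Si](C)(C)C)c(Br)c1OCc1ccccc1 | intermediate
14 | lithium 3,5-bis(benzyloxy)-4-[(2S)-1-(tert-butoxycarbonyl)piperidin-2-yl]-2-(trimethylsilyl)phenolate | CC(C)(C)OC(=O)N1CCCC[C@H]1c1c(OCc2ccccc2)cc([O-])c([Si](C)(C)C)c1OCc1ccccc1.[Li+] | intermediate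
15 | 3,5-bis(benzyloxy)-4-[(2S)-1-(tert-butoxycarbonyl)piperidin-2-yl]-2-(trimethylsilyl)phenyl trifluoromethanesulfonate | CC(C)(C)OC(=O)N1CCCC[C@H]1c1c(OCc2ccccc2)cc(OS(=O)(=O)C(F)(F)F)c([Si](C)(C)C)c1OCc1ccccc1 | intermediate
16 | 1-(benzyloxy)-4-ethynylbenzene | C#Cc1ccc(OCc2ccccc2)cc1 | starting material
17 | 3-[4-(benzyloxy)phenyl]propiolic acid | OC(=O)C#Cc1ccc(OCc2ccccc2)cc1 | intermediate
18 | tert-butyl (2S)-2-[2,6-bis(benzyloxy)-3,4-didehydrophenyl]piperidine-1-carboxylate (aryne) | CC(C)(C)OC(=O)N1CCCC[C@H]1C1=C(OCc2ccccc2)C#CC=C1OCc1ccccc1 | intermediate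
19 | cesium 3,5-bis(benzyloxy)-2-{3-[4-(benzyloxy)phenyl]prop-2-ynoyl}-4-[(2S)-1-(tert-butoxycarbonyl)piperidin-2-yl]phenolate | CC(C)(C)OC(=O)N1CCCC[C@H]1c1c(OCc2ccccc2)cc([O-])c(C(=O)C#Cc2ccc(OCc3ccccc3)cc2)c1OCc1ccccc1.[Cs+] | intermediate
20 | tert-butyl (2S)-2-[5,7-bis(benzyloxy)-2-[4-(benzyloxy)phenyl]-4-oxo-4H-chromen-6-yl]piperidine-1-carboxylate | CC(C)(C)OC(=O)N1CCCC[C@H]1c1c(OCc2ccccc2)cc2c(c1OCc1ccccc1)C(=O)C=C(c1ccc(OCc3ccccc3)cc1)O2 | intermediate
21 | tert-butyl (2S)-2-[(2S,4S)-5,7-bis(benzyloxy)-2-[4-(benzyloxy)phenyl]-4-hydroxychroman-6-yl]piperidine-1-carboxylate | CC(C)(C)OC(=O)N1CCCC[C@H]1c1c(OCc2ccccc2)cc2c(c1OCc1ccccc1)[C@@H](O)C[C@@H](c1ccc(OCc3ccccc3)cc1)O2 | intermediate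
22 | (2S,4S)-5,7-bis(benzyloxy)-2-[4-(benzyloxy)phenyl]-6-[(2S)-1-methylpiperidin-2-yl]chroman-4-ol | CN1CCCC[C@H]1c1c(OCc2ccccc2)cc2c(c1OCc1ccccc1)[C@@H](O)C[C@@H](c1ccc(OCc3ccccc3)cc1)O2 | intermediate
23 | (2S)-5,7-bis(benzyloxy)-2-[4-(benzyloxy)phenyl]-6-[(2S)-1-methylpiperidin-2-yl]chroman-4-one | CN1CCCC[C@H]1c1c(OCc2ccccc2)cc2c(c1OCc1ccccc1)C(=O)C[C@@H](c1ccc(OCc3ccccc3)cc1)O2 | intermediate
24 | (2S)-5,7-dihydroxy-2-(4-hydroxyphenyl)-6-[(2S)-1-methylpiperidin-2-yl]chroman-4-one | CN1CCCC[C@H]1c1c(O)cc2c(c1O)C(=O)C[C@@H](c1ccc(O)cc1)O2 | target

## Step count and least certain steps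

Total step count: 13. Longest linear sequence: 12 steps (steps 1 to 7 and 9 to 13, from 1); the second branch is step 8 followed by steps 9 to 13.

**Step 9 (key step).** The most likely failures are protonation of the aryl anion before acyl transfer (simple O-arylation of the acid), thermal loss of the Boc group followed by N-arylation, or 5-exo closure. All stem from the high temperature the insertion needs and from the proton the acid brings in. The fallback sets out from 11. Iodination with N-iodosuccinimide at one of the two equivalent ortho positions should give tert-butyl (2S)-2-[2,6-bis(benzyloxy)-4-hydroxy-3-iodophenyl]piperidine-1-carboxylate F1. A carbonylative Sonogashira coupling–cyclisation of F1 with alkyne 16 under CO (PdCl2(PPh3)2, Et2NH, 120 °C) forms C4a–C4 and O1–C2 and comes back to the route at 20.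

**Step 4.** The risk is poor or reversed facial selectivity, because the two ortho benzyloxy oxygens can compete with the sulfinyl oxygen for magnesium, together with slow addition to a hindered, electron-rich aldimine. The fallback sets out from 3.
- Addition of 7 to the aldehyde gives 1-[2,6-bis(benzyloxy)-4-(methoxymethoxy)phenyl]-5-chloropentan-1-ol F2.
- Dess–Martin oxidation gives 1-[2,6-bis(benzyloxy)-4-(methoxymethoxy)phenyl]-5-chloropentan-1-one F3.
- Condensation with 4 (Ti(OEt)4, heat) gives (R)-N-{1-[2,6-bis(benzyloxy)-4-(methoxymethoxy)phenyl]-5-chloropentylidene}-2-methylpropane-2-sulfinamide F4.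
- Hydride reduction with LiBHEt3 at −78 °C (open transition state; NaBH4, through the cyclic one, if the sense must be reversed) gives 8, and KOtBu closes it to 9, where the route is rejoined.

**Step 7.** The risks are proton quench of the aryllithium by a neighbouring benzylic C–H before the silyl group migrates (loss of bromine without silylation), and incomplete triflation of the hindered phenoxide. The fallback sets out from 11.
- Isopropyl isocyanate and Et3N give tert-butyl (2S)-2-{2,6-bis(benzyloxy)-4-[(propan-2-ylcarbamoyl)oxy]phenyl}piperidine-1-carboxylate F5.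
- In-situ N-silylation (TMSOTf, TMEDA), carbamate-directed ortho-lithiation (n-BuLi, −78 °C) and a TMSCl quench give tert-butyl (2S)-2-{2,6-bis(benzyloxy)-4-[(propan-2-ylcarbamoyl)oxy]-3-(trimethylsilyl)phenyl}piperidine-1-carboxylate F6.
- DBU and Et2NH cleave the carbamate and PhNTf2, added to the same flask, triflates the phenoxide, returning to 15.

**Step 10.** The risk is insufficient facial selectivity at C2, since the catalyst must control a hindered, polyoxygenated flavone and may be mismatched with C2''; arene over-reduction is a lesser risk. The fallback sets out from 20.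
- Conjugate reduction with LiBH(s-Bu)3 (THF, −78 °C) gives tert-butyl (2S)-2-[(2RS)-5,7-bis(benzyloxy)-2-[4-(benzyloxy)phenyl]-4-oxochroman-6-yl]piperidine-1-carboxylate F7 as both C2 epimers.
- Transfer hydrogenation with RuCl(p-cymene)[(S,S)-TsDPEN] and HCO2H/Et3N (antipode chosen so that the 2S epimer reacts) reduces one epimer to the cis carbinol 21, where the route is rejoined. This is a kinetic resolution, helped here by the epimers being diastereomers.
- The unreacted 2R epimer is equilibrated with base through the chalcone and recycled.

**Step 11.** The risk is sluggish or incomplete reduction of the hindered carbamate, leading to N–H amine or recovered carbamate. The fallback sets out from 21.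
- Dess–Martin oxidation gives tert-butyl (2S)-2-[(2S)-5,7-bis(benzyloxy)-2-[4-(benzyloxy)phenyl]-4-oxochroman-6-yl]piperidine-1-carboxylate F8.
- TFA in CH2Cl2 at 0 °C gives (2S)-5,7-bis(benzyloxy)-2-[4-(benzyloxy)phenyl]-6-[(2S)-piperidin-2-yl]chroman-4-one F9.
- Reductive methylation (aqueous HCHO, NaBH(OAc)3) returns to the route at 23.

**Step 13.** The risk is over-reduction: hydrogenolysis of the benzylic C2–O1 or C2''–N bond, or reduction of the C4 carbonyl, all of which are benzylic on an electron-rich ring. The fallback sets out from 23 and ends at 24: Lewis-acid debenzylation with BCl3 and pentamethylbenzene as cation scavenger (CH2Cl2, −78 °C), which is non-reductive and passes through no new compound.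

## Further compounds

F1 | step 9 | tert-butyl (2S)-2-[2,6-bis(benzyloxy)-4-hydroxy-3-iodophenyl]piperidine-1-carboxylate | CC(C)(C)OC(=O)N1CCCC[C@H]1c1c(OCc2ccccc2)cc(O)c(I)c1OCc1ccccc1
F2 | step 4 | 1-[2,6-bis(benzyloxy)-4-(methoxymethoxy)phenyl]-5-chloropentan-1-ol (racemic) | OC(CCCCCl)c1c(OCc2ccccc2)cc(OCOC)cc1OCc1ccccc1
F3 | step 4 | 1-[2,6-bis(benzyloxy)-4-(methoxymethoxy)phenyl]-5-chloropentan-1-one | O=C(CCCCCl)c1c(OCc2ccccc2)cc(OCOC)cc1OCc1ccccc1
F4 | step 4 | (R)-N-{1-[2,6-bis(benzyloxy)-4-(methoxymethoxy)phenyl]-5-chloropentylidene}-2-methylpropane-2-sulfinamide | CC(C)(C)[S@@](=O)N=C(CCCCCl)c1c(OCc2ccccc2)cc(OCOC)cc1OCc1ccccc1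
F5 | step 7 | tert-butyl (2S)-2-{2,6-bis(benzyloxy)-4-[(propan-2-ylcarbamoyl)oxy]phenyl}piperidine-1-carboxylate | CC(C)(C)OC(=O)N1CCCC[C@H]1c1c(OCc2ccccc2)cc(OC(=O)NC(C)C)cc1OCc1ccccc1
F6 | step 7 | tert-butyl (2S)-2-{2,6-bis(benzyloxy)-4-[(propan-2-ylcarbamoyl)oxy]-3-(trimethylsilyl)phenyl}piperidine-1-carboxylate | CC(C)(C)OC(=O)N1CCCC[C@H]1c1c(OCc2ccccc2)cc(OC(=O)NC(C)C)c([Si](C)(C)C)c1OCc1ccccc1
F7 | step 10 | tert-butyl (2S)-2-[(2RS)-5,7-bis(benzyloxy)-2-[4-(benzyloxy)phenyl]-4-oxochroman-6-yl]piperidine-1-carboxylate (both C2 epimers) | CC(C)(C)OC(=O)N1CCCC[C@H]1c1c(OCc2ccccc2)cc2c(c1OCc1ccccc1)C(=O)CC(c1ccc(OCc3ccccc3)cc1)O2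
F8 | step 11 | tert-butyl (2S)-2-[(2S)-5,7-bis(benzyloxy)-2-[4-(benzyloxy)phenyl]-4-oxochroman-6-yl]piperidine-1-carboxylate | CC(C)(C)OC(=O)N1CCCC[C@H]1c1c(OCc2ccccc2)cc2c(c1OCc1ccccc1)C(=O)C[C@@H](c1ccc(OCc3ccccc3)cc1)O2
F9 | step 11 | (2S)-5,7-bis(benzyloxy)-2-[4-(benzyloxy)phenyl]-6-[(2S)-piperidin-2-yl]chroman-4-one | N1CCCC[C@H]1c1c(OCc2ccccc2)cc2c(c1OCc1ccccc1)C(=O)C[C@@H](c1ccc(OCc3ccccc3)cc1)O2
F0 | step 13 | none | none
A1 | alternative 1 | (2S)-2-[2,6-bis(benzyloxy)-4-(methoxymethoxy)phenyl]-1-[(R)-tert-butylsulfinyl]piperidine | CC(C)(C)[S@@](=O)N1CCCC[C@H]1c1c(OCc2ccccc2)cc(OCOC)cc1OCc1ccccc1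
A2 | alternative 2 | 1-tert-butyl 2-methyl (2S)-piperidine-1,2-dicarboxylate | CC(C)(C)OC(=O)N1CCCC[C@H]1C(=O)OC
A3 | alternative 2 | tert-butyl (2S)-2-{[tri(propan-2-yl)silyl]oxyethynyl}piperidine-1-carboxylate | CC(C)(C)OC(=O)N1CCCC[C@H]1C#CO[Si](C(C)C)(C(C)C)C(C)C
A4 | alternative 2 | 3-[(4-methoxybenzyl)oxy]cyclobut-2-en-1-one | COc1ccc(COC2=CC(=O)C2)cc1
A5 | alternative 2 | tert-butyl (2S)-2-[2-hydroxy-4-[(4-methoxybenzyl)oxy]-6-(triisopropylsilyloxy)phenyl]piperidine-1-carboxylate | CC(C)(C)OC(=O)N1CCCC[C@H]1c1c(O)cc(OCc2ccc(OC)cc2)cc1O[Si](C(C)C)(C(C)C)C(C)C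
A6 | alternative 3 | (3S)-3-{3,5-bis(benzyloxy)-4-[(2S)-1-methylpiperidin-2-yl]phenoxy}-3-{4-[(benzyloxycarbonyl)oxy]phenyl}propanoic acid | CN1CCCC[C@H]1c1c(OCc2ccccc2)cc(O[C@@H](CC(=O)O)c2ccc(OC(=O)OCc3ccccc3)cc2)cc1OCc1ccccc1
A7 | alternative 3 | benzyl 4-[(2S)-5,7-bis(benzyloxy)-6-[(2S)-1-methylpiperidin-2-yl]-4-oxochroman-2-yl]phenyl carbonate | CN1CCCC[C@H]1c1c(OCc2ccccc2)cc2c(c1OCc1ccccc1)C(=O)C[C@@H](c1ccc(OC(=O)OCc3ccccc3)cc1)O2
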